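**Retrosynthetic overview**

1. Target ⇒ last-step site- and face-selective epoxidation of the E ring alkene; primary acetate and tertiary alcohol ⇒ acetate opening of a terminal 2,2-disubstituted epoxide; enone ⇒ aldol condensation of a cyclobutyl methyl ketone with (S)-2-methyloxirane-2-carbaldehyde.
2. E-configured nine-membered diene ⇒ its Z isomer (epoxidation, then phosphorus-betaine olefin inversion); exocyclic methylidene ⇒ ring ketone (Wittig) after equilibration of the ring fusion to trans.
3. Nine-membered ketone ⇒ Claisen ring expansion of a cyclobutane-fused 2-methylidene-7-vinyloxepane, made in the flask from the seven-membered lactone by carbonyl methylenation; this forms the ring CH2–CH2 bond between the CH2 next to the methylidene-bearing carbon and the CH2 next to the epoxide CH.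
4. Enabling feature: in the nine-membered ring that CH2–CH2 bond lies between the carbon carrying the exocyclic CH2 (a masked C=O) and the epoxide CH–C(CH3) unit (a masked CH=C(CH3)), i.e. the O=C–CH2–CH2–CH=C pattern of a Claisen product, so the ring can be grown by two atoms from a seven-membered cyclic enol ether.
5. Lactone ⇒ Baeyer–Villiger oxidation of an α-methyl-α-vinyl bicyclo[4.2.0]octanone ⇒ enantioselective [2+2] photocycloaddition of cyclohex-2-enone with a ketal-masked isopropenyl methyl ketone. Ring order: cyclobutane (on the six-membered ring), seven-membered lactone, nine-membered carbocycle, epoxide last.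

Key step: step 7

Remark: the Claisen ring expansion is taken to give the Z (cis) nine-membered alkene, as expected for a [3,3] shift through an oxepane-bridged chair transition state; the E geometry is therefore installed afterwards by stereospecific alkene inversion.

**Route**

Step 1
Reactants: 1 3-methylbut-3-en-2-one
Product: 2 2-methyl-2-(prop-1-en-2-yl)-1,3-dioxolane
Conditions: (TMSOCH2)2, TMSOTf (cat.), CH2Cl2, −78 to −20 °C
Reagents that add atoms: 1,2-bis(trimethylsilyloxy)ethane, C[Si](C)(C)OCCO[Si](C)(C)C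
Why: Acid-free TMSOTf-catalysed ketalisation with the bis-silyl ether, driven by Si–O–Si bond formation, masks the carbonyl without conjugate addition or double-bond migration and gives a 1,1-disubstituted alkene carrying the future acetyl group in bulky, protected form.

Step 2
Reactants: 2 2-methyl-2-(prop-1-en-2-yl)-1,3-dioxolane; 3 cyclohex-2-en-1-one
Product: 5 (1R,6R,7R)-7-methyl-7-(2-methyl-1,3-dioxolan-2-yl)bicyclo[4.2.0]octan-2-one (cis-fused), via trans-fused photoadduct 4 (not isolated)
Conditions: 2 (excess), chiral prolinol-derived B-aryl oxazaborolidine activated by AlBr3 (50 mol %, enantiomer giving the 6R adduct), hν (366 nm), CH2Cl2, −75 °C; then basic Al2O3, rt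
Reagents that add atoms: none
Why: Enantioselective Lewis-acid-catalysed enone–alkene [2+2] photocycloaddition: the chiral complex of 3 is excited selectively and shields one enone face (sets the β-carbon), the alkene adds head-to-tail as 1,1-dialkylethylenes do (CH2 to the α-carbon), the tert-alkyl-like dioxolanyl group closes into the exo position so that the methyl group is cis to the six-membered ring (sets the quaternary carbon), and basic alumina epimerises the α-carbon of 4 to the stable cis ring fusion.

Step 3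
Reactants: 5 (1R,6R,7R)-7-methyl-7-(2-methyl-1,3-dioxolan-2-yl)bicyclo[4.2.0]octan-2-one
Product: 7 (1R,6R,7R)-3-(1-hydroxyethyl)-7-methyl-7-(2-methyl-1,3-dioxolan-2-yl)bicyclo[4.2.0]octan-2-one (epimers at the two new centres), via lithium enolate 6 (not isolated)
Conditions: LiN(iPr)2, THF, −78 °C; CH3CHO; H2O
Reagents that add atoms: acetaldehyde, CC=O
Why: Kinetic deprotonation occurs at the unhindered α-CH2 and not at the ring-fusion α-CH, and aldol addition brings in the two carbons of the future vinyl group; the two new stereocentres are removed in steps 4 and 5.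

Step 4
Reactants: 7 (1R,6R,7R)-3-(1-hydroxyethyl)-7-methyl-7-(2-methyl-1,3-dioxolan-2-yl)bicyclo[4.2.0]octan-2-one
Product: 9 (1R,3E,6R,7R)-3-ethylidene-7-methyl-7-(2-methyl-1,3-dioxolan-2-yl)bicyclo[4.2.0]octan-2-one, via mesylate 8 (not isolated)
Conditions: MsCl, Et3N, CH2Cl2, 0 °C; then DBU, rt
Reagents that add atoms: none
Why: Mesylation and DBU-induced E1cB elimination give the conjugated exocyclic enone, for which the E isomer (methyl away from the carbonyl) is the thermodynamically preferred one.

Step 5
Reactants: 9 (1R,3E,6R,7R)-3-ethylidene-7-methyl-7-(2-methyl-1,3-dioxolan-2-yl)bicyclo[4.2.0]octan-2-one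
Product: 11 (1R,6R,7R)-3-ethenyl-3,7-dimethyl-7-(2-methyl-1,3-dioxolan-2-yl)bicyclo[4.2.0]octan-2-one (epimers at C3), via potassium dienolate 10 (not isolated)
Conditions: KOtBu, t-BuOH/THF, 0 °C; MeI
Reagents that add atoms: iodomethane, CI
Why: Deconjugative α-alkylation: equilibrating γ-deprotonation gives the extended dienolate, which is methylated at its α-carbon to build the α-methyl-α-vinyl quaternary centre; this centre becomes sp2 in step 7, so both epimers are carried on.

Step 6
Reactants: 11 (1R,6R,7R)-3-ethenyl-3,7-dimethyl-7-(2-methyl-1,3-dioxolan-2-yl)bicyclo[4.2.0]octan-2-one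
Product: 12 (1R,7R,8R)-4-ethenyl-4,8-dimethyl-8-(2-methyl-1,3-dioxolan-2-yl)-3-oxabicyclo[5.2.0]nonan-2-one (epimers at C4)
Conditions: mCPBA, NaHCO3, CH2Cl2, 0 °C to rt
Reagents that add atoms: 3-chloroperoxybenzoic acid, OOC(=O)c1cccc(Cl)c1
Why: Baeyer–Villiger oxidation: in the Criegee adduct the quaternary, allylically stabilised α-carbon migrates with retention in preference to the secondary cyclobutyl carbon, placing oxygen between the carbonyl and the methyl/vinyl-bearing carbon, while the monosubstituted vinyl group should be epoxidised more slowly under buffered conditions.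

Step 7
Reactants: 12 (1R,7R,8R)-4-ethenyl-4,8-dimethyl-8-(2-methyl-1,3-dioxolan-2-yl)-3-oxabicyclo[5.2.0]nonan-2-one
Product: 14 (1R,4Z,9R,11R)-4,11-dimethyl-11-(2-methyl-1,3-dioxolan-2-yl)bicyclo[7.2.0]undec-4-en-8-one (cis-fused), via enol ether 13 (not isolated)
Conditions: Cp2TiMe2 (2.5 equiv), toluene, 75 °C, dark; filtration through basic Al2O3; xylene, 140 °C
Reagents that add atoms: dimethyltitanocene, C[Ti](C)(C1C=CC=C1)C1C=CC=C1
Why: Cp2TiMe2 loses methane to give Cp2Ti=CH2, which methylenates the lactone carbonyl (oxatitanacyclobutane, then loss of Cp2Ti=O) to the 2-methylidene-7-vinyloxepane 13; this allyl vinyl ether then undergoes a thermal Claisen [3,3] rearrangement in which the new CH2–CH2 bond forms between the titanium-derived methylidene carbon and the vinyl terminus while the ring C–O bond to the quaternary carbon breaks and the ketone appears. The closest known reaction type is the Claisen ring expansion of 2-methylidene-6-vinyltetrahydropyrans, obtained by titanium methylenation of lactones, to cyclooct-4-enones, applied here one ring size higher. The nine-membered carbocycle is closed by two-atom ring enlargement of the seven-membered oxacycle through a bridged chair-like transition state, not by end-to-end cyclisation, so no high dilution is needed. No new stereocentre is formed (both carbons of the new bond are CH2), the quaternary ether carbon is erased so that both of its epimers converge, and the cyclobutane centres are untouched; the only stereo-element set is the ring alkene, where the oxepane tether forces the ring CH2 on the allylic carbon into the pseudo-axial position and so gives the Z alkene. The step needs the [3,3] shift to win over ionisation or elimination of the tertiary allylic ether and over exo-to-endo enol ether isomerisation, which the neutral titanium reagent, the base-treated filtration and the high rate of rearrangement of a tertiary allylic vinyl ether should secure; removing titanium residues before heating prevents methylenation of the still cis-fused ketone.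

Step 8
Reactants: 14 (1R,4Z,9R,11R)-4,11-dimethyl-11-(2-methyl-1,3-dioxolan-2-yl)bicyclo[7.2.0]undec-4-en-8-one
Product: 15 (1R,4Z,9S,11R)-4,11-dimethyl-11-(2-methyl-1,3-dioxolan-2-yl)bicyclo[7.2.0]undec-4-en-8-one (trans-fused)
Conditions: NaOMe (cat.), MeOH, rt
Reagents that add atoms: none
Why: Enolate-mediated epimerisation equilibrates the α-carbon at the ring fusion to the trans-fused cyclobutane/nine-membered junction, expected to be the more stable one (ring bonds trans on the cyclobutane, acyl-bearing bond cis-1,3 to the dioxolanyl group), which sets this stereocentre as in the target.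

Step 9
Reactants: 15 (1R,4Z,9S,11R)-4,11-dimethyl-11-(2-methyl-1,3-dioxolan-2-yl)bicyclo[7.2.0]undec-4-en-8-one
Product: 16 2-[(1R,4Z,9S,11R)-4,11-dimethyl-8-methylidenebicyclo[7.2.0]undec-4-en-11-yl]-2-methyl-1,3-dioxolane
Conditions: Ph3PCH3Br, KOtBu, toluene, 80 °C
Reagents that add atoms: methyltriphenylphosphonium bromide, C[P+](c1ccccc1)(c1ccccc1)c1ccccc1.[Br-]
Why: Wittig methylenation with the unstabilised ylide converts the ring ketone into the exocyclic methylidene group and fixes the ring-fusion centre, which is no longer enolisable.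

Step 10
Reactants: 16 2-[(1R,4Z,9S,11R)-4,11-dimethyl-8-methylidenebicyclo[7.2.0]undec-4-en-11-yl]-2-methyl-1,3-dioxolane
Product: 17 2-[(1R,4R,5S,9S,11R)-4,5-epoxy-4,11-dimethyl-8-methylidenebicyclo[7.2.0]undecan-11-yl]-2-methyl-1,3-dioxolane (cis-epoxide, drawn as one face isomer)
Conditions: mCPBA (1 equiv), NaHCO3, CH2Cl2, 0 °C
Reagents that add atoms: 3-chloroperoxybenzoic acid, OOC(=O)c1cccc(Cl)c1
Why: Prilezhaev epoxidation is selective for the more nucleophilic trisubstituted ring alkene over the 1,1-disubstituted methylidene group and is syn-stereospecific, giving a cis-epoxide; the face attacked is immaterial because step 11 erases both epoxide stereocentres.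

Step 11
Reactants: 17 2-[(1R,4R,5S,9S,11R)-4,5-epoxy-4,11-dimethyl-8-methylidenebicyclo[7.2.0]undecan-11-yl]-2-methyl-1,3-dioxolane
Product: 20 2-[(1R,4E,9S,11R)-4,11-dimethyl-8-methylidenebicyclo[7.2.0]undec-4-en-11-yl]-2-methyl-1,3-dioxolane, via lithium alkoxide phosphine 18 (not isolated), via phosphonium betaine 19 (not isolated)
Conditions: Ph2PH, n-BuLi, THF, 0 °C to rt; then MeI, rt
Reagents that add atoms: none
Why: Phosphorus-betaine olefin inversion: the phosphide opens the epoxide by SN2 attack at the secondary carbon (inversion), P-methylation gives the betaine, and after C–C bond rotation a Wittig-type syn-elimination of Ph2P(O)Me delivers the alkene of opposite geometry, converting the Z-cyclononene stereospecifically into the strained E-cyclononene.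

Step 12
Reactants: 20 2-[(1R,4E,9S,11R)-4,11-dimethyl-8-methylidenebicyclo[7.2.0]undec-4-en-11-yl]-2-methyl-1,3-dioxolane
Product: 21 1-[(1R,4E,9S,11R)-4,11-dimethyl-8-methylidenebicyclo[7.2.0]undec-4-en-11-yl]ethan-1-one
Conditions: PPTS (cat.), THF/H2O, 50 °C
Reagents that add atoms: water, O
Why: Mild acid-catalysed hydrolysis of the dioxolane frees the methyl ketone; the weak acid is chosen so that the acid-sensitive E-cyclononene/methylidene diene is not protonated.

Step 13
Reactants: 22 (R)-(2-methyloxiran-2-yl)methanol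
Product: 23 (S)-2-methyloxirane-2-carbaldehyde
Conditions: TEMPO (cat.), PhI(OAc)2, CH2Cl2, rt; used as solution
Reagents that add atoms: none
Why: Oxoammonium-mediated oxidation converts the primary alcohol into the aldehyde under non-basic, non-aqueous conditions that leave the epoxide intact; the quaternary stereocentre cannot epimerise.

Step 14
Reactants: 21 1-[(1R,4E,9S,11R)-4,11-dimethyl-8-methylidenebicyclo[7.2.0]undec-4-en-11-yl]ethan-1-one; 23 (S)-2-methyloxirane-2-carbaldehyde
Product: 25 3-hydroxy-1-[(1R,4E,9S,11R)-4,11-dimethyl-8-methylidenebicyclo[7.2.0]undec-4-en-11-yl]-3-[(2S)-2-methyloxiran-2-yl]propan-1-one (carbinol epimers), via lithium enolate 24 (not isolated)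
Conditions: LiN(iPr)2, THF, −78 °C; 23; H2O
Reagents that add atoms: none
Why: Directed aldol addition: the ketone can be enolised only at its methyl group (the other α-carbon is quaternary) and the aldehyde has no α-hydrogen, so the cross-aldol is unambiguous; the carbinol centre is removed in step 15 and the epoxide centre of 23 is untouched.

Step 15
Reactants: 25 3-hydroxy-1-[(1R,4E,9S,11R)-4,11-dimethyl-8-methylidenebicyclo[7.2.0]undec-4-en-11-yl]-3-[(2S)-2-methyloxiran-2-yl]propan-1-one
Product: 27 (2E)-1-[(1R,4E,9S,11R)-4,11-dimethyl-8-methylidenebicyclo[7.2.0]undec-4-en-11-yl]-3-[(2R)-2-methyloxiran-2-yl]prop-2-en-1-one, via mesylate 26 (not isolated)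
Conditions: MsCl, Et3N, CH2Cl2, 0 °C; then DBU, rt
Reagents that add atoms: none
Why: Mesylation and E1cB elimination give the E-enone (the favoured geometry for a 1,2-disubstituted enone) and leave the 2,2-disubstituted epoxide in place.

Step 16
Reactants: 27 (2E)-1-[(1R,4E,9S,11R)-4,11-dimethyl-8-methylidenebicyclo[7.2.0]undec-4-en-11-yl]-3-[(2R)-2-methyloxiran-2-yl]prop-2-en-1-one
Product: 28 (2R,3E)-2-hydroxy-2-methyl-5-oxo-5-[(1R,4E,9S,11R)-4,11-dimethyl-8-methylidenebicyclo[7.2.0]undec-4-en-11-yl]pent-3-en-1-yl acetate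
Conditions: CsOAc, AcOH, DMF, 60 °C
Reagents that add atoms: acetic acid (acetate delivered as CsOAc), CC(=O)O
Why: Acetate opens the 2,2-disubstituted epoxide by SN2 attack at the unhindered CH2 terminus (the tertiary carbon is hindered and deactivated by the adjacent enone), installing the primary acetate and freeing the tertiary alcohol with retention of its R configuration; acetic acid protonates the alkoxide and regenerates acetate.

Step 17
Reactants: 28 (2R,3E)-2-hydroxy-2-methyl-5-oxo-5-[(1R,4E,9S,11R)-4,11-dimethyl-8-methylidenebicyclo[7.2.0]undec-4-en-11-yl]pent-3-en-1-yl acetate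
Product: 29 (2R,3E)-2-hydroxy-2-methyl-5-oxo-5-[(1R,4R,6R,10S,12R)-4,12-dimethyl-9-methylidene-5-oxatricyclo[8.2.0.0(4,6)]dodecan-12-yl]pent-3-en-1-yl acetate (CNP0186939.2)
Conditions: mCPBA (1 equiv), NaHCO3, CH2Cl2, 0 °C
Reagents that add atoms: 3-chloroperoxybenzoic acid, OOC(=O)c1cccc(Cl)c1
Why: Prilezhaev epoxidation of the strained, most electron-rich trisubstituted E-alkene (the enone alkene is deactivated, the methylidene less nucleophilic) is stereospecific and gives the trans-epoxide, and the peracid should attack the exposed outer face of the E-cyclononene, the facial preference by which β-caryophyllene gives its natural 4,5-oxide with this configuration at both epoxide carbons.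

**Compound list**

1 | 3-methylbut-3-en-2-one | CC(=O)C(C)=C | starting material
2 | 2-methyl-2-(prop-1-en-2-yl)-1,3-dioxolane | CC(=C)C1(C)OCCO1 | intermediate
3 | cyclohex-2-en-1-one | O=C1C=CCCC1 | starting material
4 | (1S,6R,7R)-7-methyl-7-(2-methyl-1,3-dioxolan-2-yl)bicyclo[4.2.0]octan-2-one, trans-fused | O=C1CCC[C@@H]2[C@@H]1C[C@@]2(C)C3(C)OCCO3 | intermediate
5 | (1R,6R,7R)-7-methyl-7-(2-methyl-1,3-dioxolan-2-yl)bicyclo[4.2.0]octan-2-one, cis-fused, dioxolanyl exo | O=C1CCC[C@@H]2[C@H]1C[C@@]2(C)C3(C)OCCO3 | intermediate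
6 | lithium enolate of 5 (enolised towards the CH2) | [Li+].[O-]C1=CCC[C@@H]2[C@H]1C[C@@]2(C)C3(C)OCCO3 | intermediate
7 | (1R,6R,7R)-3-(1-hydroxyethyl)-7-methyl-7-(2-methyl-1,3-dioxolan-2-yl)bicyclo[4.2.0]octan-2-one, C3 and carbinol centres undefined | O=C1C(C(C)O)CC[C@@H]2[C@H]1C[C@@]2(C)C3(C)OCCO3 | intermediate
8 | methanesulfonate of 7 | O=C1C(C(C)OS(C)(=O)=O)CC[C@@H]2[C@H]1C[C@@]2(C)C3(C)OCCO3 | intermediate
9 | (1R,3E,6R,7R)-3-ethylidene-7-methyl-7-(2-methyl-1,3-dioxolan-2-yl)bicyclo[4.2.0]octan-2-one | O=C1/C(=C/C)CC[C@@H]2[C@H]1C[C@@]2(C)C3(C)OCCO3 | intermediate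
10 | potassium dienolate of 9 (3-ethenyl-2-enolate) | [K+].[O-]C1=C(C=C)CC[C@@H]2[C@H]1C[C@@]2(C)C3(C)OCCO3 | intermediate
11 | (1R,6R,7R)-3-ethenyl-3,7-dimethyl-7-(2-methyl-1,3-dioxolan-2-yl)bicyclo[4.2.0]octan-2-one, C3 undefined | O=C1C(C)(C=C)CC[C@@H]2[C@H]1C[C@@]2(C)C3(C)OCCO3 | intermediate
12 | (1R,7R,8R)-4-ethenyl-4,8-dimethyl-8-(2-methyl-1,3-dioxolan-2-yl)-3-oxabicyclo[5.2.0]nonan-2-one, cis-fused, C4 undefined | O=C1OC(C)(C=C)CC[C@@H]2[C@H]1C[C@@]2(C)C3(C)OCCO3 | intermediate
13 | (1R,7R,8R)-4-ethenyl-4,8-dimethyl-2-methylidene-8-(2-methyl-1,3-dioxolan-2-yl)-3-oxabicyclo[5.2.0]nonane, C4 undefined | C=C1OC(C)(C=C)CC[C@@H]2[C@H]1C[C@@]2(C)C3(C)OCCO3 | intermediate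
14 | (1R,4Z,9R,11R)-4,11-dimethyl-11-(2-methyl-1,3-dioxolan-2-yl)bicyclo[7.2.0]undec-4-en-8-one, cis-fused | O=C1CC/C=C(C)\CC[C@@H]2[C@H]1C[C@@]2(C)C3(C)OCCO3 | intermediate
15 | (1R,4Z,9S,11R)-4,11-dimethyl-11-(2-methyl-1,3-dioxolan-2-yl)bicyclo[7.2.0]undec-4-en-8-one, trans-fused | O=C1CC/C=C(C)\CC[C@@H]2[C@@H]1C[C@@]2(C)C3(C)OCCO3 | intermediate
16 | 2-[(1R,4Z,9S,11R)-4,11-dimethyl-8-methylidenebicyclo[7.2.0]undec-4-en-11-yl]-2-methyl-1,3-dioxolane | C=C1CC/C=C(C)\CC[C@@H]2[C@@H]1C[C@@]2(C)C3(C)OCCO3 | intermediate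
17 | 2-[(1R,4R,5S,9S,11R)-4,5-epoxy-4,11-dimethyl-8-methylidenebicyclo[7.2.0]undecan-11-yl]-2-methyl-1,3-dioxolane, cis-epoxide (its face isomer, if formed, converges identically) | C=C1CC[C@@H]2O[C@]2(C)CC[C@@H]3[C@@H]1C[C@@]3(C)C4(C)OCCO4 | intermediate
18 | lithium alkoxide of the ring-opened β-hydroxy phosphine (Ph2P on the former epoxide CH, anti to O) | C=C1CC[C@@H](P(c2ccccc2)c2ccccc2)[C@@]([O-])(C)CC[C@@H]3[C@@H]1C[C@@]3(C)C4(C)OCCO4.[Li+] | intermediate
19 | P-methylated betaine of 18 | C=C1CC[C@@H]([P+](C)(c2ccccc2)c2ccccc2)[C@@]([O-])(C)CC[C@@H]3[C@@H]1C[C@@]3(C)C4(C)OCCO4 | intermediate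
20 | 2-[(1R,4E,9S,11R)-4,11-dimethyl-8-methylidenebicyclo[7.2.0]undec-4-en-11-yl]-2-methyl-1,3-dioxolane | C=C1CC/C=C(C)/CC[C@@H]2[C@@H]1C[C@@]2(C)C3(C)OCCO3 | intermediate
21 | 1-[(1R,4E,9S,11R)-4,11-dimethyl-8-methylidenebicyclo[7.2.0]undec-4-en-11-yl]ethan-1-one | C=C1CC/C=C(C)/CC[C@@H]2[C@@H]1C[C@@]2(C)C(C)=O | intermediate
22 | (R)-(2-methyloxiran-2-yl)methanol ((R)-2-methylglycidol) | OC[C@]1(C)CO1 | starting material
23 | (S)-2-methyloxirane-2-carbaldehyde | O=C[C@]1(C)CO1 | intermediate
24 | lithium enolate of 21 (methyl side) | C=C1CC/C=C(C)/CC[C@@H]2[C@@H]1C[C@@]2(C)C(=C)[O-].[Li+] | intermediate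
25 | 3-hydroxy-1-[(1R,4E,9S,11R)-4,11-dimethyl-8-methylidenebicyclo[7.2.0]undec-4-en-11-yl]-3-[(2S)-2-methyloxiran-2-yl]propan-1-one, carbinol centre undefined | C=C1CC/C=C(C)/CC[C@@H]2[C@@H]1C[C@@]2(C)C(=O)CC(O)[C@]3(C)CO3 | intermediate
26 | methanesulfonate of 25 | C=C1CC/C=C(C)/CC[C@@H]2[C@@H]1C[C@@]2(C)C(=O)CC(OS(C)(=O)=O)[C@]3(C)CO3 | intermediate
27 | (2E)-1-[(1R,4E,9S,11R)-4,11-dimethyl-8-methylidenebicyclo[7.2.0]undec-4-en-11-yl]-3-[(2R)-2-methyloxiran-2-yl]prop-2-en-1-one | C=C1CC/C=C(C)/CC[C@@H]2[C@@H]1C[C@@]2(C)C(=O)/C=C/[C@]3(C)CO3 | intermediate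
28 | (2R,3E)-2-hydroxy-2-methyl-5-oxo-5-[(1R,4E,9S,11R)-4,11-dimethyl-8-methylidenebicyclo[7.2.0]undec-4-en-11-yl]pent-3-en-1-yl acetate | C=C1CC/C=C(C)/CC[C@@H]2[C@@H]1C[C@@]2(C)C(=O)/C=C/[C@@](C)(O)COC(C)=O | intermediate
29 | (2R,3E)-2-hydroxy-2-methyl-5-oxo-5-[(1R,4R,6R,10S,12R)-4,12-dimethyl-9-methylidene-5-oxatricyclo[8.2.0.0(4,6)]dodecan-12-yl]pent-3-en-1-yl acetate | C=C1CC[C@H]2O[C@]2(C)CC[C@@H]2[C@@H]1C[C@@]2(C)C(=O)/C=C/[C@@](C)(O)COC(C)=O | target

**Step count and risks**

Total steps: 17. Longest linear sequence: 16 steps (1 to 29 through steps 1–12 and 14–17; step 13 is the side branch).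

Steps most likely to fail:

Step 2. The dioxolane oxygens may compete with the enone for the aluminium Lewis acid, or the ketal may ionise, so that enantiofacial control is lost. The fallback sets out from 2 and 3 and replaces catalytic control by resolution. Uncatalysed irradiation (350 nm, CH2Cl2, −40 °C) followed by basic Al2O3 should give the racemic cis-fused adduct, that is 5 together with the enantiomer of 5 F2, the trans-fused adducts 4 and the enantiomer of 4 F1 being epimerised on the alumina. Condensation of the racemate with SAMP, (S)-1-amino-2-(methoxymethyl)pyrrolidine, gives the SAMP hydrazone of 5 F3 and the SAMP hydrazone of the enantiomer F4, which are diastereomers and are separated by chromatography. Ozonolysis of F3 (O3, CH2Cl2, −78 °C) returns enantiopure 5, where the route is rejoined.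

Step 7. Methylenation of the hindered tertiary-alkyl lactone carbonyl may be incomplete, or the tertiary allylic C–O bond of 13 may undergo heterolysis and elimination in competition with the sigmatropic shift. The fallback sets out from 12 and makes the same CH2–CH2 bond by an ionic ring closure. LiCH2SO2Ph (2.2 equiv, THF, −78 °C) opens the lactone to the hydroxy β-keto sulfone F5. Pd(PPh3)4 (zerovalent palladium, catalytic) with Et3B in THF at high dilution ionises the tertiary allylic alcohol, and intramolecular Tsuji–Trost alkylation by the sulfonyl-stabilised carbon at the unsubstituted allyl terminus should close the less strained Z-cyclononene, giving the cyclic α-sulfonyl ketone F6. Reductive desulfonylation with aluminium amalgam in wet THF returns 14.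

Step 11. SN2 attack of the phosphide on the hindered trisubstituted epoxide may be sluggish or misdirected, or the betaine may collapse back to epoxide instead of rotating and eliminating. The fallback sets out from 17. KOH in DMSO/H2O (120 °C) opens the epoxide by anti attack at the secondary carbon to the trans-diol F7. Thiocarbonyldiimidazole (toluene, 110 °C) converts it into the cyclic thionocarbonate F8. Corey–Winter fragmentation with P(OMe)3 (110 °C), a stereospecific syn-cycloelimination, turns this anti-diol derivative into the E-alkene 20, where the route is rejoined.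

**Further compounds**

F1 | step 2 | (1R,6S,7S)-7-methyl-7-(2-methyl-1,3-dioxolan-2-yl)bicyclo[4.2.0]octan-2-one, enantiomer of 4 | O=C1CCC[C@H]2[C@H]1C[C@]2(C)C3(C)OCCO3
F2 | step 2 | (1S,6S,7S)-7-methyl-7-(2-methyl-1,3-dioxolan-2-yl)bicyclo[4.2.0]octan-2-one, enantiomer of 5 | O=C1CCC[C@H]2[C@@H]1C[C@]2(C)C3(C)OCCO3
F3 | step 2 | SAMP hydrazone of 5 (C=N geometry undefined) | COC[C@@H]1CCCN1N=C2CCC[C@@H]3[C@H]2C[C@@]3(C)C4(C)OCCO4
F4 | step 2 | SAMP hydrazone of the enantiomer of 5 (C=N geometry undefined) | COC[C@@H]1CCCN1N=C2CCC[C@H]3[C@@H]2C[C@]3(C)C4(C)OCCO4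
F5 | step 7 | hydroxy β-keto sulfone from lactone opening: 1-[2-(3-hydroxy-3-methylpent-4-en-1-yl)-3-methyl-3-(2-methyl-1,3-dioxolan-2-yl)cyclobutyl]-2-(phenylsulfonyl)ethan-1-one, cyclobutane configuration as in 12, carbinol centre undefined | C=CC(C)(O)CC[C@@H]1[C@H](C(=O)CS(=O)(=O)c2ccccc2)C[C@@]1(C)C3(C)OCCO3
F6 | step 7 | (4Z)-4,11-dimethyl-11-(2-methyl-1,3-dioxolan-2-yl)-7-(phenylsulfonyl)bicyclo[7.2.0]undec-4-en-8-one, cis-fused as 14, sulfonyl-bearing centre undefined | O=C1C(S(=O)(=O)c2ccccc2)C/C=C(C)\CC[C@@H]3[C@H]1C[C@@]3(C)C4(C)OCCO4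
F7 | step 11 | trans-4,5-diol from anti opening of 17: (1R,4R,5R,9S,11R)-4,11-dimethyl-8-methylidene-11-(2-methyl-1,3-dioxolan-2-yl)bicyclo[7.2.0]undecane-4,5-diol | C=C1CC[C@@H](O)[C@@](O)(C)CC[C@@H]3[C@@H]1C[C@@]3(C)C4(C)OCCO4
F8 | step 11 | cyclic thionocarbonate of F7 | C=C1CC[C@H]2OC(=S)O[C@]2(C)CC[C@@H]3[C@@H]1C[C@@]3(C)C4(C)OCCO4
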